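Compound numbers are those of the steps below; halimane numbering is used for positions (ring A = C1–C5 and C10, ring B = C5–C10).

## The problem

Target 29 is a bicyclic halimane-type diterpenoid ester, an octalin whose rings A and B share the C5–C10 bond. C10 is trigonal (1(10)-alkene), so the ring fusion carries a single stereocentre, C5–H. Four stereocentres must be set as two vicinal pairs: quaternary C4 (methyl, methoxycarbonyl) beside C5, and tertiary C8 (methyl) beside quaternary C9 (methyl and the C11–C16 chain). The pairs are insulated from one another by the trigonal C10 and by C6–C7, so neither can simply be relayed from the other through a ring conformation. C9 is the most congested carbon and is best made early on a monocyclic ketone, where enolate alkylation trans to a neighbouring methyl is dependable; C4/C5 then need their own source of absolute control. The (E)-trisubstituted allylic acetate ionises under acid and is cleaved by base, so it should appear last, and strong acid could move the 1(10)-alkene into the tetrasubstituted 5(10) position and erase C5. The C4 ester is neopentyl and cannot be epimerised, so C4 must be correct when the quaternary centre is formed. The opening is that ester carbon–C4–C5–C10=C1 is a γ,δ-unsaturated ester: C4–C5 is the bond of a Claisen rearrangement of a C1 allylic ester, and tying C4 back to C1 through C3–C2 as a δ-lactone makes that rearrangement close ring A, place the alkene at 1(10) and hand the C1 configuration to C5.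

## Retrosynthesis

**Side chain (29 ⇒ 28 ⇒ 26 ⇒ 25 ⇒ 24 ⇒ 22).** The acetate is removed first (29 ⇒ 28). In 28 the C13–C16 and C14–C15 bonds are cut together, which leads to terminal alkyne 26. Syn methylmetalation of an alkyne followed by hydroxymethylation fixes the 13E geometry by mechanism, whereas olefination of a methyl ketone would give an E/Z mixture. Alkyne 26 comes by one-carbon homologation of aldehyde 25, and 25 from allyl compound 22 through alcohol 24. The allyl group is thus a three-carbon spectator (C11–C13) that survives every earlier step; the forward steps need only distinguish a monosubstituted alkene from the trisubstituted 1(10)-alkene and spare a hindered ester.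

**C19 methyl (22 ⇒ 21 ⇒ 20 ⇒ 18).** The C4 methyl trans to H-5 is traced to a carboxyl group through iodide 21 and alcohol 20. This detour is forced by the key step: its topology puts the former lactone carbonyl trans to H-5, so an α-methyl lactone would give the wrong C4 epimer. A malonate-type lactone puts the methoxycarbonyl group cis to H-5 as required and leaves the free carboxyl to be reduced to methyl. The forward steps must reduce an acid beside a methyl ester and an allyl group, and deoxygenate a neopentyl position without ionic rearrangement.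

**Ring A (18 ⇒ 15, key disconnection).** The C4–C5 bond is cut and C1–O reconnected, which turns the octalin acid 18 into the monocyclic α-methoxycarbonyl δ-lactone 15. Two contiguous stereocentres, one quaternary, are exchanged for a single carbinol centre at C1, and C4 of 15 need not be defined. The forward reaction must be a [3,3] shift through the boat that the C2–C3 tether enforces, fast enough to outrun ionisation of the allylic C–O bond.

**Lactone and C1 (15 ⇒ 14 ⇒ 13).** The lactone C–O bond is opened to δ-hydroxy malonate 14, and the C1–H bond is traced to enone 13. A reagent-controlled ketone reduction is preferred to a diastereoselective carbonyl addition because C1 is too remote from C8/C9 for useful substrate control. The reduction must be 1,2-selective and must not touch the allyl group.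

**C1–C10 (13 ⇒ 12 ⇒ 8 + 11).** Cutting the bond between the carbinol carbon and the ring gives alkenyl triflate 8 and aldehyde 11, joined as alcohol 12 and oxidised to 13. An alkenylchromium coupling is chosen over alkenyllithium or carbonylative palladium chemistry because it tolerates the acidic malonate C–H and the esters. An acylpalladium intermediate would in addition sit five atoms from the allyl group and could cyclise onto it.

**Fragments (11 ⇒ 9 + 10; 8 ⇒ 6 ⇒ 3 + 4 ⇒ 1).** Aldehyde 11 is the Michael adduct of dimethyl malonate 9 and acrolein 10. Triflate 8 derives from ketone 6, which has α-hydrogens on one side only. In 6 the C9–C11 bond is cut to allyl bromide 4 and the regiodefined enolate stored as silyl enol ether 3. The C8–methyl bond of 3 is cut to 2-methylcyclohex-2-en-1-one 1, with the absolute configuration set by a catalytic asymmetric conjugate methylation and C9 set by alkylation trans to the new methyl.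

## Roads not taken

**Alternative 1:** The C2–C3 and C4–C5 bonds are cut, for a catalytic asymmetric Diels–Alder reaction of the ring B vinylcyclohexene ketal A1 with methacrolein A2 under a chiral oxazaborolidinium Lewis acid, giving the exo adduct A3.
- Merits: the step is convergent and catalytic, and it installs C4 with methyl and a formyl group (cis to H-5) already in the right places. Only an oxidation and esterification are needed at C4, whereas the chosen plan spends three steps (10–12) turning a carboxyl into a methyl; on this point the cycloaddition is clearly better.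
- Weak points: the required regiochemistry joins the α-carbon of A2 to the ring terminus of the diene, making a quaternary centre next to a tertiary one. More seriously, ring B arrives bare. C9 would have to be made quaternary by two successive alkylations of a β,γ-unsaturated ketone, with facial selectivity governed only by the distant C5. C8 would come from a late methylenation and hydrogenation that must distinguish several alkenes and choose a face, and the 1(10)-alkene could drift into conjugation on the way.
- Comparison: the chosen plan sets C8/C9 first by well-understood chemistry and relays C4/C5 intramolecularly, which is worth the extra steps at C19.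

**Alternative 2:** The C9–C10 bond is cut, for a reductive Heck cyclisation of the ring A enol triflate A4. Zerovalent palladium inserts into the C10–O bond, the alkenylpalladium adds 6-exo to the 1,1-disubstituted alkene, and the neopentylpalladium (no β-hydrogen) is reduced by a hydride donor to the C9 methyl of A5.
- Merits: the most congested bond is made last and catalytically, the 1(10)-alkene ends exactly in place, two side-chain carbons are already attached, and no carboxyl-to-methyl reduction is needed.
- Weak points: the configuration of the quaternary C9 rests on the face of alkene insertion, which only the single C8 methyl in a flexible tether controls. A4 needs C4, C5 and C8 set beforehand, and C8 is too far from C4/C5 to be relayed, so two independent sources of asymmetry are required.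
- Comparison: the route would probably be of similar length to the chosen one. The chosen plan offers stereochemical outcomes fixed by mechanism (trans enolate alkylation, suprafacial [3,3] transfer, enforced boat) rather than by a conformational preference that would have to be found by trial.

**Alternative 3:** The C8–C9 bond is cut, for an Ireland–Claisen ring contraction of the ring-A-fused lactone A6. O-silylation of its enolate and heating would form C8–C9, break C6–O and give acid A7 with a 6(7)-alkene and a carboxyl on C9.
- Merits: it is the same reaction class as the chosen plan, and an ordinary α-methyl lactone enolate should rearrange faster than the malonate-type ketene acetal used here; the chosen plan must compensate with forcing conditions. The vicinal C8/C9 pair is made in one step.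
- Weak points: the boat geometry gives the cis C8/C9 dimethyl relation only from a Z-propenyl group, whose methyl lies under the C5–C10 tether. The bond formed joins a fully substituted ketene acetal carbon to a secondary alkene carbon. A6 must already carry C4, C5 and C6, so the C4 quaternary centre is postponed rather than solved. After the step an extra 6(7)-alkene must be hydrogenated beside the 1(10)-alkene, and the neopentyl C11 carboxyl must be extended by five carbons.
- Comparison: the chosen plan has the slower sigmatropic step but a far simpler precursor and a shorter finish.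

Key step: step 9

Assumption: the facial sense of the conjugate methylation in step 1 is set by the ligand enantiomer; the enantiomer meant is the one that gives the (3R) enolate.

## Route

Step 1
Reactants: 1 2-methylcyclohex-2-en-1-one
Product: 3 [(3R)-2,3-dimethylcyclohex-1-en-1-yl]oxy(trimethyl)silane, via dimethylaluminium enolate 2 (not isolated)
Conditions: AlMe3 (1.3 equiv), Cu(OTf)2 (2 mol%), chiral BINOL-derived N,N-bis(1-phenylethyl)phosphoramidite (4 mol%), Et2O, −30 °C; then TMSOTf, −30 → 0 °C
Reagents that add atoms: trimethylaluminium C[Al](C)C; trimethylsilyl trifluoromethanesulfonate C[Si](C)(C)OS(=O)(=O)C(F)(F)F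
Why: Copper-catalysed asymmetric conjugate addition of AlMe3 to the 2-substituted enone; the phosphoramidite controls the face and sets C8 (3R), and O-silylation of the aluminium enolate stores its regiochemistry in 3.

Step 2
Reactants: 3 [(3R)-2,3-dimethylcyclohex-1-en-1-yl]oxy(trimethyl)silane; 4 allyl bromide
Product: 6 (2S,3R)-2,3-dimethyl-2-(prop-2-en-1-yl)cyclohexan-1-one, via lithium enolate 5 (not isolated)
Conditions: MeLi, THF, 0 °C → rt; then DMPU, 4, −78 → 0 °C
Reagents that add atoms: none
Why: Methyllithium cleaves the silyl enol ether to the regiodefined lithium enolate (enolate regeneration and C-alkylation); allyl bromide should attack anti to the pseudoaxial C3 methyl, placing the allyl group trans to it and setting quaternary C9 with the two methyls cis.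

Step 3
Reactants: 6 (2S,3R)-2,3-dimethyl-2-(prop-2-en-1-yl)cyclohexan-1-one
Product: 8 (5R,6S)-5,6-dimethyl-6-(prop-2-en-1-yl)cyclohex-1-en-1-yl trifluoromethanesulfonate, via potassium enolate 7 (not isolated)
Conditions: KN(SiMe3)2, THF, −78 °C; then PhNTf2, −78 → 0 °C
Reagents that add atoms: N-phenylbis(trifluoromethanesulfonimide) O=S(=O)(N(c1ccccc1)S(=O)(=O)C(F)(F)F)C(F)(F)F
Why: Kinetic enolate O-triflation; 6 has α-hydrogens on one side only, so a single enol triflate can form and no stereocentre is touched.

Step 4
Reactants: 9 dimethyl malonate; 10 acrolein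
Product: 11 dimethyl 2-(3-oxopropyl)propanedioate
Conditions: 9 (4 equiv), NaOMe (5 mol%), MeOH, 0 °C, slow addition of 10; AcOH quench; distillation
Reagents that add atoms: none
Why: Base-catalysed Michael addition of a malonate to an enal; excess malonate and slow addition of acrolein suppress double addition and polymerisation.

Step 5
Reactants: 8 (5R,6S)-5,6-dimethyl-6-(prop-2-en-1-yl)cyclohex-1-en-1-yl trifluoromethanesulfonate; 11 dimethyl 2-(3-oxopropyl)propanedioate
Product: 12 dimethyl 2-{3-[(5R,6S)-5,6-dimethyl-6-(prop-2-en-1-yl)cyclohex-1-en-1-yl]-3-hydroxypropyl}propanedioate (both C1 epimers)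
Conditions: CrCl2 (4 equiv), NiCl2 (2 mol%), degassed DMF, rt; neutral aqueous work-up, used promptly
Reagents that add atoms: none
Why: Nozaki–Hiyama–Kishi coupling: NiCl2 activates the alkenyl triflate and the resulting alkenylchromium species adds to the aldehyde while tolerating esters, the acidic malonate C–H and the allyl group; the C1 configuration is not controlled here and is erased in step 6.

Step 6
Reactants: 12 dimethyl 2-{3-[(5R,6S)-5,6-dimethyl-6-(prop-2-en-1-yl)cyclohex-1-en-1-yl]-3-hydroxypropyl}propanedioate (both C1 epimers)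
Product: 13 dimethyl 2-{3-[(5R,6S)-5,6-dimethyl-6-(prop-2-en-1-yl)cyclohex-1-en-1-yl]-3-oxopropyl}propanedioate
Conditions: Dess–Martin periodinane (1.2 equiv), NaHCO3, CH2Cl2, 0 °C → rt
Reagents that add atoms: none
Why: Dess–Martin oxidation of a secondary allylic alcohol under buffered conditions; both C1 epimers converge on one enone and the malonate C–H is left alone at this stoichiometry.

Step 7
Reactants: 13 dimethyl 2-{3-[(5R,6S)-5,6-dimethyl-6-(prop-2-en-1-yl)cyclohex-1-en-1-yl]-3-oxopropyl}propanedioate
Product: 14 dimethyl 2-{(3S)-3-[(5R,6S)-5,6-dimethyl-6-(prop-2-en-1-yl)cyclohex-1-en-1-yl]-3-hydroxypropyl}propanedioate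
Conditions: (R)-2-methyl-CBS-oxazaborolidine (0.2 equiv), catecholborane (1.8 equiv), toluene, −78 °C; MeOH quench, pH 7 buffer
Reagents that add atoms: none
Why: Corey–Bakshi–Shibata reduction with catecholborane, which does not hydroborate the allyl group at −78 °C; with the α-branched alkenyl group as the large substituent and the methylene chain as the small one, the (R)-catalyst should give the (1S)-carbinol by reagent control, the remote C8/C9 centres having little influence.

Step 8
Reactants: 14 dimethyl 2-{(3S)-3-[(5R,6S)-5,6-dimethyl-6-(prop-2-en-1-yl)cyclohex-1-en-1-yl]-3-hydroxypropyl}propanedioate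
Product: 15 methyl (6S)-6-[(5R,6S)-5,6-dimethyl-6-(prop-2-en-1-yl)cyclohex-1-en-1-yl]-2-oxooxane-3-carboxylate (C3 epimers)
Conditions: PPTS (10 mol%), toluene, 5 Å molecular sieves, 60 °C
Reagents that add atoms: none
Why: Acid-catalysed intramolecular transesterification (lactonisation) of a δ-hydroxy malonate to the six-membered lactone; the weak acid is chosen so that the allylic C1–O bond is not ionised, and either C4 epimer serves because C4 becomes trigonal in step 9.

Step 9
Reactants: 15 methyl (6S)-6-[(5R,6S)-5,6-dimethyl-6-(prop-2-en-1-yl)cyclohex-1-en-1-yl]-2-oxooxane-3-carboxylate (C3 epimers)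
Product: 18 (1S,5S,6R,8aS)-1-(methoxycarbonyl)-5,6-dimethyl-5-(prop-2-en-1-yl)-1,2,3,5,6,7,8,8a-octahydronaphthalene-1-carboxylic acid, via silyl ketene acetal 16 (not isolated), via trimethylsilyl ester 17 (not isolated)
Conditions: Et3N (5 equiv), TMSOTf (2 equiv), toluene, 0 °C → rt; then 110 °C (sealed vessel); then 1 M HCl, THF, 0 °C
Reagents that add atoms: none
Why: Soft enolisation of the β-dicarbonyl lactone gives silyl ketene acetal 16, in which silyl migration between the two carbonyl oxygens makes the ring-oxygen-silylated isomer available; on heating, this isomer undergoes a concerted [3,3] shift across C4=C(OSi)–O–C1–C10=C5 that forms C4–C5, breaks C1–O and gives silyl ester 17, hydrolysed to 18 on work-up. The closest known reaction type is the Ireland–Claisen ring contraction of 6-alkenyl δ-lactone silyl ketene acetals to cyclohexenecarboxylic acids, here in its slower malonate-type form. Ring A closes neither by exo nor by endo attack but by sigmatropic ring contraction: the six-membered lactone is exchanged for the carbocycle C1–C2–C3–C4–C5–C10 through a bicyclo[2.2.2]-like boat array in which C2–C3 is the third bridge. C5 is set by C1, because bond formation is suprafacial and C4 arrives on the face of C5=C10 from which the (1S) C–O bond departs, the face that also carries the C9 methyl. C4 is set by the enforced boat: the ring carbonyl carbon lies over C10 and ends anti to H-5, leaving the methoxycarbonyl group cis to H-5 whatever the C4 configuration of 15. Both selectivities are therefore intramolecular and topological; beyond them the step needs rate and survival of the allylic C1–O bond, which excess amine (no free Lewis acid) and a non-polar solvent should secure. Ring B can adopt the half-chair with the C9 methyl pseudoequatorial, so the siloxy group of the boat should pass over C9 without a prohibitive clash.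

Step 10
Reactants: 18 (1S,5S,6R,8aS)-1-(methoxycarbonyl)-5,6-dimethyl-5-(prop-2-en-1-yl)-1,2,3,5,6,7,8,8a-octahydronaphthalene-1-carboxylic acid
Product: 20 methyl (1S,5S,6R,8aS)-1-(hydroxymethyl)-5,6-dimethyl-5-(prop-2-en-1-yl)-1,2,3,5,6,7,8,8a-octahydronaphthalene-1-carboxylate, via mixed carbonic anhydride 19 (not isolated)
Conditions: ClCO2Et, Et3N, THF, −10 °C; then NaBH4, THF/H2O, 0 °C
Reagents that add atoms: none
Why: Mixed-anhydride activation and NaBH4 reduction convert the free acid chemoselectively into the primary alcohol; the methyl ester and both alkenes are inert to NaBH4 here, whereas borane would hydroborate the allyl group.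

Step 11
Reactants: 20 methyl (1S,5S,6R,8aS)-1-(hydroxymethyl)-5,6-dimethyl-5-(prop-2-en-1-yl)-1,2,3,5,6,7,8,8a-octahydronaphthalene-1-carboxylate
Product: 21 methyl (1R,5S,6R,8aS)-1-(iodomethyl)-5,6-dimethyl-5-(prop-2-en-1-yl)-1,2,3,5,6,7,8,8a-octahydronaphthalene-1-carboxylate
Conditions: I2, PPh3, imidazole, toluene, 90 °C
Reagents that add atoms: iodine [I][I]
Why: Garegg–Samuelsson (Appel-type) iodination through the alkoxyphosphonium salt; displacement at the neopentyl carbon is slow but no β-hydrogen is available for elimination, and the neutral medium spares the ester and alkenes (the descriptor at C4 changes by priority only).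

Step 12
Reactants: 21 methyl (1R,5S,6R,8aS)-1-(iodomethyl)-5,6-dimethyl-5-(prop-2-en-1-yl)-1,2,3,5,6,7,8,8a-octahydronaphthalene-1-carboxylate
Product: 22 methyl (1S,5S,6R,8aS)-1,5,6-trimethyl-5-(prop-2-en-1-yl)-1,2,3,5,6,7,8,8a-octahydronaphthalene-1-carboxylate
Conditions: Bu3SnH (1.5 equiv), AIBN (cat.), benzene, 80 °C
Reagents that add atoms: none
Why: Radical-chain dehalogenation with Bu3SnH; iodine abstraction is fast and the primary C19 radical should be reduced before it can add to the 1(10)-alkene or undergo a 1,2-acyl shift, giving the C19 methyl without disturbing C4.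

Step 13
Reactants: 22 methyl (1S,5S,6R,8aS)-1,5,6-trimethyl-5-(prop-2-en-1-yl)-1,2,3,5,6,7,8,8a-octahydronaphthalene-1-carboxylate
Product: 24 methyl (1S,5S,6R,8aS)-5-(3-hydroxypropyl)-1,5,6-trimethyl-1,2,3,5,6,7,8,8a-octahydronaphthalene-1-carboxylate, via B-alkyl-9-BBN adduct 23 (not isolated)
Conditions: 9-BBN, THF, 0 °C → rt; then NaOH, H2O2, 0 °C → rt
Reagents that add atoms: hydrogen peroxide OO
Why: Anti-Markovnikov hydroboration–oxidation; the bulky borane reacts only with the monosubstituted alkene and leaves the trisubstituted 1(10)-alkene and the hindered ester.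

Step 14
Reactants: 24 methyl (1S,5S,6R,8aS)-5-(3-hydroxypropyl)-1,5,6-trimethyl-1,2,3,5,6,7,8,8a-octahydronaphthalene-1-carboxylate
Product: 25 methyl (1S,5S,6R,8aS)-1,5,6-trimethyl-5-(3-oxopropyl)-1,2,3,5,6,7,8,8a-octahydronaphthalene-1-carboxylate
Conditions: Dess–Martin periodinane, NaHCO3, CH2Cl2, rt
Reagents that add atoms: none
Why: Dess–Martin oxidation of a primary alcohol stops cleanly at the aldehyde.

Step 15
Reactants: 25 methyl (1S,5S,6R,8aS)-1,5,6-trimethyl-5-(3-oxopropyl)-1,2,3,5,6,7,8,8a-octahydronaphthalene-1-carboxylate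
Product: 26 methyl (1S,5S,6R,8aS)-5-(but-3-yn-1-yl)-1,5,6-trimethyl-1,2,3,5,6,7,8,8a-octahydronaphthalene-1-carboxylate
Conditions: dimethyl (1-diazo-2-oxopropyl)phosphonate, K2CO3, MeOH, 0 °C → rt
Reagents that add atoms: dimethyl (1-diazo-2-oxopropyl)phosphonate CC(=O)C(=[N+]=[N-])P(=O)(OC)OC
Why: Ohira–Bestmann (Seyferth–Gilbert) homologation: the diazomethylphosphonate anion formed in situ adds to the aldehyde and the alkylidene carbene rearranges to the terminal alkyne; the mild medium cannot epimerise any centre.

Step 16
Reactants: 26 methyl (1S,5S,6R,8aS)-5-(but-3-yn-1-yl)-1,5,6-trimethyl-1,2,3,5,6,7,8,8a-octahydronaphthalene-1-carboxylate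
Product: 28 methyl (1S,5S,6R,8aS)-5-[(3E)-5-hydroxy-3-methylpent-3-en-1-yl]-1,5,6-trimethyl-1,2,3,5,6,7,8,8a-octahydronaphthalene-1-carboxylate, via alkenylalane 27 (not isolated)
Conditions: AlMe3 (3 equiv), Cp2ZrCl2 (0.25 equiv), CH2Cl2, 0 °C → rt; volatiles removed; THF, n-BuLi (1 equiv), −78 °C; (CH2O)n, −78 °C → rt; dilute HCl
Reagents that add atoms: trimethylaluminium C[Al](C)C; formaldehyde (as paraformaldehyde) C=O
Why: Zirconium-catalysed methylalumination (Negishi carboalumination) adds methyl and aluminium syn across the terminal alkyne with methyl on the internal carbon, which fixes the 13E geometry; the alkenylalane, activated as its aluminate, is hydroxymethylated by formaldehyde with retention.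

Step 17
Reactants: 28 methyl (1S,5S,6R,8aS)-5-[(3E)-5-hydroxy-3-methylpent-3-en-1-yl]-1,5,6-trimethyl-1,2,3,5,6,7,8,8a-octahydronaphthalene-1-carboxylate
Product: 29 methyl (1S,5S,6R,8aS)-5-[(3E)-5-(acetyloxy)-3-methylpent-3-en-1-yl]-1,5,6-trimethyl-1,2,3,5,6,7,8,8a-octahydronaphthalene-1-carboxylate
Conditions: Ac2O, pyridine, DMAP (cat.), CH2Cl2, rt
Reagents that add atoms: acetic anhydride CC(=O)OC(C)=O
Why: DMAP-catalysed acetylation of the primary allylic alcohol under basic, non-ionising conditions gives the target.

## Compound list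

1 | 2-methylcyclohex-2-en-1-one | CC1=CCCCC1=O | starting material
2 | dimethylaluminium (3R)-2,3-dimethylcyclohex-1-en-1-olate | C[C@@H]1CCCC(O[Al](C)C)=C1C | intermediate (not isolated)
3 | [(3R)-2,3-dimethylcyclohex-1-en-1-yl]oxy(trimethyl)silane | C[C@@H]1CCCC(O[Si](C)(C)C)=C1C | intermediate
4 | allyl bromide (3-bromoprop-1-ene) | C=CCBr | starting material
5 | lithium (3R)-2,3-dimethylcyclohex-1-en-1-olate | C[C@@H]1CCCC(O[Li])=C1C | intermediate (not isolated)
6 | (2S,3R)-2,3-dimethyl-2-(prop-2-en-1-yl)cyclohexan-1-one | O=C1CCC[C@@H](C)[C@]1(C)CC=C | intermediate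
7 | potassium (5R,6S)-5,6-dimethyl-6-(prop-2-en-1-yl)cyclohex-1-en-1-olate | [K]OC1=CCC[C@@H](C)[C@]1(C)CC=C | intermediate (not isolated)
8 | (5R,6S)-5,6-dimethyl-6-(prop-2-en-1-yl)cyclohex-1-en-1-yl trifluoromethanesulfonate | FC(F)(F)S(=O)(=O)OC1=CCC[C@@H](C)[C@]1(C)CC=C | intermediate
9 | dimethyl malonate | COC(=O)CC(=O)OC | starting material
10 | acrolein | C=CC=O | starting material
11 | dimethyl 2-(3-oxopropyl)propanedioate | COC(=O)C(CCC=O)C(=O)OC | intermediate
12 | dimethyl 2-{3-[(5R,6S)-5,6-dimethyl-6-(prop-2-en-1-yl)cyclohex-1-en-1-yl]-3-hydroxypropyl}propanedioate (both C1 epimers) | COC(=O)C(CCC(O)C1=CCC[C@@H](C)[C@]1(C)CC=C)C(=O)OC | intermediate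
13 | dimethyl 2-{3-[(5R,6S)-5,6-dimethyl-6-(prop-2-en-1-yl)cyclohex-1-en-1-yl]-3-oxopropyl}propanedioate | COC(=O)C(CCC(=O)C1=CCC[C@@H](C)[C@]1(C)CC=C)C(=O)OC | intermediate
14 | dimethyl 2-{(3S)-3-[(5R,6S)-5,6-dimethyl-6-(prop-2-en-1-yl)cyclohex-1-en-1-yl]-3-hydroxypropyl}propanedioate | COC(=O)C(CC[C@H](O)C1=CCC[C@@H](C)[C@]1(C)CC=C)C(=O)OC | intermediate
15 | methyl (6S)-6-[(5R,6S)-5,6-dimethyl-6-(prop-2-en-1-yl)cyclohex-1-en-1-yl]-2-oxooxane-3-carboxylate (C3 epimers) | COC(=O)C1CC[C@H](OC1=O)C2=CCC[C@@H](C)[C@]2(C)CC=C | intermediate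
16 | methyl (2S)-2-[(5R,6S)-5,6-dimethyl-6-(prop-2-en-1-yl)cyclohex-1-en-1-yl]-6-[(trimethylsilyl)oxy]-3,4-dihydro-2H-pyran-5-carboxylate | COC(=O)C1=C(O[Si](C)(C)C)O[C@@H](CC1)C2=CCC[C@@H](C)[C@]2(C)CC=C | intermediate (not isolated)
17 | 1-methyl 1-trimethylsilyl (1R,5S,6R,8aS)-5,6-dimethyl-5-(prop-2-en-1-yl)-3,5,6,7,8,8a-hexahydronaphthalene-1,1(2H)-dicarboxylate | COC(=O)[C@@]1(C(=O)O[Si](C)(C)C)CCC=C2[C@@H]1CC[C@@H](C)[C@]2(C)CC=C | intermediate (not isolated)
18 | (1S,5S,6R,8aS)-1-(methoxycarbonyl)-5,6-dimethyl-5-(prop-2-en-1-yl)-1,2,3,5,6,7,8,8a-octahydronaphthalene-1-carboxylic acid | COC(=O)[C@@]1(C(O)=O)CCC=C2[C@@H]1CC[C@@H](C)[C@]2(C)CC=C | intermediate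
19 | ethyl carbonic (1R,5S,6R,8aS)-1-(methoxycarbonyl)-5,6-dimethyl-5-(prop-2-en-1-yl)-1,2,3,5,6,7,8,8a-octahydronaphthalene-1-carboxylic anhydride | COC(=O)[C@@]1(C(=O)OC(=O)OCC)CCC=C2[C@@H]1CC[C@@H](C)[C@]2(C)CC=C | intermediate (not isolated)
20 | methyl (1S,5S,6R,8aS)-1-(hydroxymethyl)-5,6-dimethyl-5-(prop-2-en-1-yl)-1,2,3,5,6,7,8,8a-octahydronaphthalene-1-carboxylate | COC(=O)[C@@]1(CO)CCC=C2[C@@H]1CC[C@@H](C)[C@]2(C)CC=C | intermediate
21 | methyl (1R,5S,6R,8aS)-1-(iodomethyl)-5,6-dimethyl-5-(prop-2-en-1-yl)-1,2,3,5,6,7,8,8a-octahydronaphthalene-1-carboxylate | COC(=O)[C@@]1(CI)CCC=C2[C@@H]1CC[C@@H](C)[C@]2(C)CC=C | intermediate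
22 | methyl (1S,5S,6R,8aS)-1,5,6-trimethyl-5-(prop-2-en-1-yl)-1,2,3,5,6,7,8,8a-octahydronaphthalene-1-carboxylate | COC(=O)[C@@]1(C)CCC=C2[C@@H]1CC[C@@H](C)[C@]2(C)CC=C | intermediate
23 | methyl (1S,5S,6R,8aS)-5-[3-(9-borabicyclo[3.3.1]nonan-9-yl)propyl]-1,5,6-trimethyl-1,2,3,5,6,7,8,8a-octahydronaphthalene-1-carboxylate | COC(=O)[C@@]1(C)CCC=C2[C@@H]1CC[C@@H](C)[C@]2(C)CCCB3C4CCCC3CCC4 | intermediate (not isolated)
24 | methyl (1S,5S,6R,8aS)-5-(3-hydroxypropyl)-1,5,6-trimethyl-1,2,3,5,6,7,8,8a-octahydronaphthalene-1-carboxylate | COC(=O)[C@@]1(C)CCC=C2[C@@H]1CC[C@@H](C)[C@]2(C)CCCO | intermediate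
25 | methyl (1S,5S,6R,8aS)-1,5,6-trimethyl-5-(3-oxopropyl)-1,2,3,5,6,7,8,8a-octahydronaphthalene-1-carboxylate | COC(=O)[C@@]1(C)CCC=C2[C@@H]1CC[C@@H](C)[C@]2(C)CCC=O | intermediate
26 | methyl (1S,5S,6R,8aS)-5-(but-3-yn-1-yl)-1,5,6-trimethyl-1,2,3,5,6,7,8,8a-octahydronaphthalene-1-carboxylate | COC(=O)[C@@]1(C)CCC=C2[C@@H]1CC[C@@H](C)[C@]2(C)CCC#C | intermediate
27 | methyl (1S,5S,6R,8aS)-5-[(3E)-4-(dimethylalumanyl)-3-methylbut-3-en-1-yl]-1,5,6-trimethyl-1,2,3,5,6,7,8,8a-octahydronaphthalene-1-carboxylate | COC(=O)[C@@]1(C)CCC=C2[C@@H]1CC[C@@H](C)[C@]2(C)CC/C(C)=C/[Al](C)C | intermediate (not isolated)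
28 | methyl (1S,5S,6R,8aS)-5-[(3E)-5-hydroxy-3-methylpent-3-en-1-yl]-1,5,6-trimethyl-1,2,3,5,6,7,8,8a-octahydronaphthalene-1-carboxylate | COC(=O)[C@@]1(C)CCC=C2[C@@H]1CC[C@@H](C)[C@]2(C)CC/C(C)=C/CO | intermediate
29 | methyl (1S,5S,6R,8aS)-5-[(3E)-5-(acetyloxy)-3-methylpent-3-en-1-yl]-1,5,6-trimethyl-1,2,3,5,6,7,8,8a-octahydronaphthalene-1-carboxylate | COC(=O)[C@@]1(C)CCC=C2[C@@H]1CC[C@@H](C)[C@]2(C)CC/C(C)=C/COC(C)=O | target

## Step count and risks

Total step count: 17. Longest linear sequence: 16 steps (steps 1–3 and 5–17, from 1 to 29); step 4 is a one-step branch.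

Least certain steps:

**Step 9 (key step).**
- Most likely failure: a sluggish rearrangement, because the ester-substituted ketene acetal is electron-poor and the boat is enforced. Prolonged heating would then let the allylic C1–O bond ionise, with elimination to dienes or loss of the C1 to C5 transfer. Crowding between the siloxy group and C9 on the reacting face would add to this.
- Fallback, setting out from 14 and returning at 20 (it replaces steps 8–10): the same C4–C5 bond would be made by an intramolecular Tsuji–Trost alkylation. Alcohol 14 would be converted into its methyl carbonate F1 (ClCO2Me, pyridine). F1 would be cyclised with Pd(PPh3)4 in THF; zerovalent palladium ionises anti and the malonate attacks C5 anti to the metal, so the net result is retention on the same face as in the sigmatropic step, in a 6-endo closure to the geminal diester F2. The two esters of F2 are diastereotopic. The equatorial one, cis to H-5, should be saponified preferentially (LiOH, aqueous THF) to half-acid F3. The remaining axial ester would be reduced with LiBH4 in the presence of the carboxylate to hydroxy acid F4, and the acid methylated (Me3SiCHN2, MeOH) to give 20.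

**Step 5.**
- Most likely failure: slow oxidative addition and transmetallation at the triflate flanked by the quaternary C9, together with consumption of aldehyde 11 by self-condensation through its acidic malonate position, or premature lactonisation of the product.
- Fallback, setting out from 8 and returning at 13 (it replaces steps 5 and 6 and makes 11 unnecessary): the same coupling would be run with the simpler, non-acidic aldehyde 10 to give the bis-allylic alcohol F5. F5 would be oxidised (MnO2) to the cross-conjugated dienone F6, and dimethyl malonate 9 added under catalytic base to the unsubstituted vinyl terminus to give 13.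

**Step 7.**
- Most likely failure: weak facial discrimination, if the hindered α-branched alkenyl group and the chain are not differentiated well by the catalyst, and competing conjugate reduction of the enone by catecholborane.
- Fallback, setting out from 12 and returning at 14 (it replaces steps 6 and 7): the C1 epimers of 12 are diastereomers and would be separated by chromatography, one of them being 14. The (1R) epimer F7 would be inverted by Mitsunobu esterification with 4-nitrobenzoic acid (PPh3, DIAD) to the (1S) 4-nitrobenzoate F8, which K2CO3 in MeOH would cleave to 14.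

**Step 11.**
- Most likely failure: an impractically slow displacement at the neopentyl carbon, with the alkoxyphosphonium intermediate reverting to the alcohol on work-up or rearranging under forcing conditions.
- Fallback, setting out from 20 and returning at 22 (it replaces steps 11 and 12): the alcohol would be oxidised with Dess–Martin periodinane to the non-enolisable aldehyde F9. F9 would be condensed with tosylhydrazide to tosylhydrazone F10, which would be reduced with catecholborane followed by NaOAc·3H2O, the diazene losing nitrogen to leave the methyl group of 22.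

**Step 16.**
- Most likely failure: attack of the organometallic reagents on the C4 ester during aluminate formation, or incomplete hydroxymethylation, which would return the protonated alkene.
- Fallback, setting out from 25 and returning at 28 (it replaces steps 15 and 16): MeMgBr at −78 °C would add to the aldehyde to give secondary alcohol F11. Dess–Martin oxidation would give methyl ketone F12. Horner–Wadsworth–Emmons olefination with triethyl phosphonoacetate and NaH would give the (E)-enoate F13 after separation from its Z isomer. DIBAL-H at −78 °C would reduce the unhindered conjugated ester in preference to the neopentyl C4 ester to give 28.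

## Further compounds

F1 | step 9 | dimethyl 2-{(3S)-3-[(5R,6S)-5,6-dimethyl-6-(prop-2-en-1-yl)cyclohex-1-en-1-yl]-3-[(methoxycarbonyl)oxy]propyl}propanedioate | COC(=O)C(CC[C@H](OC(=O)OC)C1=CCC[C@@H](C)[C@]1(C)CC=C)C(=O)OC
F2 | step 9 | dimethyl (5S,6R,8aS)-5,6-dimethyl-5-(prop-2-en-1-yl)-3,5,6,7,8,8a-hexahydronaphthalene-1,1(2H)-dicarboxylate | COC(=O)C1(C(=O)OC)CCC=C2[C@@H]1CC[C@@H](C)[C@]2(C)CC=C
F3 | step 9 | (1R,5S,6R,8aS)-1-(methoxycarbonyl)-5,6-dimethyl-5-(prop-2-en-1-yl)-1,2,3,5,6,7,8,8a-octahydronaphthalene-1-carboxylic acid | OC(=O)[C@@]1(C(=O)OC)CCC=C2[C@@H]1CC[C@@H](C)[C@]2(C)CC=C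
F4 | step 9 | (1S,5S,6R,8aS)-1-(hydroxymethyl)-5,6-dimethyl-5-(prop-2-en-1-yl)-1,2,3,5,6,7,8,8a-octahydronaphthalene-1-carboxylic acid | OC(=O)[C@@]1(CO)CCC=C2[C@@H]1CC[C@@H](C)[C@]2(C)CC=C
F5 | step 5 | 1-[(5R,6S)-5,6-dimethyl-6-(prop-2-en-1-yl)cyclohex-1-en-1-yl]prop-2-en-1-ol (both carbinol epimers) | C=CC(O)C1=CCC[C@@H](C)[C@]1(C)CC=C
F6 | step 5 | 1-[(5R,6S)-5,6-dimethyl-6-(prop-2-en-1-yl)cyclohex-1-en-1-yl]prop-2-en-1-one | C=CC(=O)C1=CCC[C@@H](C)[C@]1(C)CC=C
F7 | step 7 | dimethyl 2-{(3R)-3-[(5R,6S)-5,6-dimethyl-6-(prop-2-en-1-yl)cyclohex-1-en-1-yl]-3-hydroxypropyl}propanedioate | COC(=O)C(CC[C@@H](O)C1=CCC[C@@H](C)[C@]1(C)CC=C)C(=O)OC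
F8 | step 7 | dimethyl 2-{(3S)-3-[(5R,6S)-5,6-dimethyl-6-(prop-2-en-1-yl)cyclohex-1-en-1-yl]-3-[(4-nitrobenzoyl)oxy]propyl}propanedioate | COC(=O)C(CC[C@H](OC(=O)c1ccc(cc1)[N+](=O)[O-])C2=CCC[C@@H](C)[C@]2(C)CC=C)C(=O)OC
F9 | step 11 | methyl (1S,5S,6R,8aS)-1-formyl-5,6-dimethyl-5-(prop-2-en-1-yl)-1,2,3,5,6,7,8,8a-octahydronaphthalene-1-carboxylate | COC(=O)[C@@]1(C=O)CCC=C2[C@@H]1CC[C@@H](C)[C@]2(C)CC=C
F10 | step 11 | methyl (1S,5S,6R,8aS)-5,6-dimethyl-1-{(E)-[2-(4-methylbenzenesulfonyl)hydrazinylidene]methyl}-5-(prop-2-en-1-yl)-1,2,3,5,6,7,8,8a-octahydronaphthalene-1-carboxylate | COC(=O)[C@@]1(/C=N/NS(=O)(=O)c3ccc(C)cc3)CCC=C2[C@@H]1CC[C@@H](C)[C@]2(C)CC=C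
F11 | step 16 | methyl (1S,5S,6R,8aS)-5-(3-hydroxybutyl)-1,5,6-trimethyl-1,2,3,5,6,7,8,8a-octahydronaphthalene-1-carboxylate (both carbinol epimers) | COC(=O)[C@@]1(C)CCC=C2[C@@H]1CC[C@@H](C)[C@]2(C)CCC(C)O
F12 | step 16 | methyl (1S,5S,6R,8aS)-1,5,6-trimethyl-5-(3-oxobutyl)-1,2,3,5,6,7,8,8a-octahydronaphthalene-1-carboxylate | COC(=O)[C@@]1(C)CCC=C2[C@@H]1CC[C@@H](C)[C@]2(C)CCC(C)=O
F13 | step 16 | methyl (1S,5S,6R,8aS)-5-[(3E)-5-ethoxy-3-methyl-5-oxopent-3-en-1-yl]-1,5,6-trimethyl-1,2,3,5,6,7,8,8a-octahydronaphthalene-1-carboxylate | COC(=O)[C@@]1(C)CCC=C2[C@@H]1CC[C@@H](C)[C@]2(C)CC/C(C)=C/C(=O)OCC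
A1 | alternative 1 | 7-ethenyl-1,4-dioxaspiro[4.5]dec-7-ene | C=CC1=CCCC2(C1)OCCO2
A2 | alternative 1 | methacrolein (2-methylprop-2-enal) | CC(=C)C=O
A3 | alternative 1 | (4a'S,5'S)-5'-methyl-3',4',4a',5',6',7'-hexahydro-1'H-spiro[1,3-dioxolane-2,2'-naphthalene]-5'-carbaldehyde | O=C[C@@]1(C)CCC=C2[C@@H]1CCC3(C2)OCCO3
A4 | alternative 2 | methyl (1S,2R)-2-[(3R)-6-{[tert-butyl(dimethyl)silyl]oxy}-3-methyl-4-methylidenehexyl]-1-methyl-3-{[(trifluoromethyl)sulfonyl]oxy}cyclohex-3-ene-1-carboxylate | COC(=O)[C@@]1(C)CCC=C(OS(=O)(=O)C(F)(F)F)[C@@H]1CC[C@@H](C)C(=C)CCO[Si](C)(C)C(C)(C)C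
A5 | alternative 2 | methyl (1S,5S,6R,8aS)-5-(2-{[tert-butyl(dimethyl)silyl]oxy}ethyl)-1,5,6-trimethyl-1,2,3,5,6,7,8,8a-octahydronaphthalene-1-carboxylate | COC(=O)[C@@]1(C)CCC=C2[C@@H]1CC[C@@H](C)[C@]2(C)CCO[Si](C)(C)C(C)(C)C
A6 | alternative 3 | methyl (1R,8S,8aS)-4,8-dimethyl-3-oxo-1-[(1Z)-prop-1-en-1-yl]-3,4,6,7,8,8a-hexahydro-1H-isochromene-8-carboxylate (C4 epimers) | COC(=O)[C@@]1(C)CCC=C2[C@@H]1[C@H](OC(=O)C2C)/C=C\C
A7 | alternative 3 | (1S,2R,4aS,5S)-5-(methoxycarbonyl)-1,2,5-trimethyl-1,2,4a,5,6,7-hexahydronaphthalene-1-carboxylic acid | COC(=O)[C@@]1(C)CCC=C2[C@@H]1C=C[C@@H](C)[C@]2(C)C(O)=O
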